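**Numbering.** Ring atoms: C1 is the tertiary carbinol carrying C7H2OBz, C2 bears OAc, C3 bears OBz, C4=C5 is the alkene, C6 bears OAc. These locants are kept for every intermediate. Compounds are numbered 1–20 in the order they first appear in the steps; the target is 20.

## Analysis of the target

Compound 20 is a cyclohex-4-ene whose four sp3 ring carbons C6, C1, C2 and C3 are contiguous and all oxygenated; C1 is quaternary and carries the only exocyclic carbon, C7. The configuration is (1R,2S,3R,6S): C1–OH and C2–OAc are cis, C2–OAc and C3–OBz are trans, and C6–OAc is trans to C1–OH and therefore cis to the C3 benzoate across the alkene. Five oxygens carry four acyl groups of two kinds in a fixed pattern (benzoate on C7 and C3, acetate on C2 and C6) beside one free tertiary hydroxyl. Each oxygen must therefore be introduced or unmasked individually, and acyl migration under base (C7 to C1, C3 to C2) is a standing risk. C3 and C6 are allylic esters, open to ionisation and SN2′ substitution, and any diene-stage intermediate can lose its C1 oxygen and become an arene. The difficulty lies less in the seven-carbon skeleton than in absolute control at the quaternary C1 together with the differentiated ester pattern. The enabling feature is hidden symmetry: C1 with its two arms C2=C3 and C6=C5 converging on C4 is the carbinol carbon of a para-quinol once C4 is a carbonyl, as in the achiral dienone 10. The trans C1–O/C6–O pair next to C4=C5 is what a Wharton transposition leaves from the C5,C6-epoxy ketone 12, so epoxidising one enantiotopic arm of 10 creates C1, C5 and C6 in one catalytic event.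

## Retrosynthetic reasoning

**20 to 19.** The acetyl–O bond at C2 is cut last. In 19 the C2 hydroxyl is the only one that acylates readily, because the C1 hydroxyl is tertiary. The two ring acetates thus enter at different times and never have to be told apart. The forward step must acetylate C2 without moving the C3 benzoate.

**19 to 18.** The C3–O bond to the benzoate is cut, giving the C2,C3-oxirane 18. A trans hydroxy ester is the mark of an epoxide opened by a carboxylate. C3 is both the allylic carbon and the distal carbon of a 2,3-epoxy alcohol, so attack there rather than at the hindered C2 is doubly favoured, and the benzoate arrives in its final form. The forward step needs SN2 opening with inversion at C3 and no SN2′ attack at C5.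

**18 to 17.** Both oxirane C–O bonds are removed, leading to the conjugated diene 17 with a free C1 hydroxyl. The oxirane oxygen must lie on the face of C1–OH, since it becomes the cis C2 hydroxyl. A free tertiary allylic alcohol can direct a metal-bound peroxide to exactly that face. The forward step must epoxidise C2=C3 and leave C4=C5 alone.

**17 to 16 to 15.** The Si–O bond at C1 is restored and the acetyl–O bond at C6 is cut. The C6 acetate has to be in place before the tertiary hydroxyl is freed, so that only one hydroxyl is ever exposed. Hence silyl ether 16 precedes 17, and dienol 15 precedes 16.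

**15 to 12.** The allylic alcohol unit C6(OH)–C5=C4 is the Wharton retron. C4–H and C4=C5 are traced back to C4=O and a C5–O bond, giving epoxy enone 12. This shows that the C6 oxygen was an epoxide oxygen. The forward reaction must transpose reductively without breaking C6–O or harming the esters.

**12 to 10 (key disconnection).** The C6–O and C5–O bonds are cut. The result, dienone 10, has a mirror plane through C7, C1 and C4, so three stereocentres disappear at once. No other cut exposes this symmetry. The forward step must select one of two enantiotopic enone arms by catalyst control and deliver oxygen anti to the silyloxy group by substrate control.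

**10 to 8 to 7 to 5.** These are functional-group disconnections: the Si–O bond (silyl chloride 9), the carbonyl masked as its dimethyl ketal (7), and the benzoyl–O7 bond (acid chloride 6). The order matters. The benzoate must be on C7 before the dienone is unmasked, because a free C7 alkoxide on a 4-hydroxymethyl dienone would fragment to an arene. The silyl ether goes on last because the ketal hydrolysis is acidic.

**5 to 4 to 1 and 2 (via 3).** The C1–C7 bond, the only C–C bond made in the route, is cut. The hydroxymethyl anion synthon is the silylmethyl Grignard reagent 3 made from 2, and the C7–O bond comes from oxidation of the C–Si bond in 4. The acceptor is quinone monoketal 1, whose ketal protects C4 and blocks aromatisation.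

## Alternatives that were turned down

**Alternative 1:** The ring is cut at C2–C3 and C1–C6. This leads back to (1E,3E)-buta-1,3-diene-1,4-diyl diacetate A1 and the dioxolone-derived imide A2, 3-(2-oxo-1,3-dioxole-4-carbonyl)-1,3-oxazolidin-2-one. A chiral bis(oxazoline)–Cu(OTf)2 complex chelating the imide would give cycloadduct A3 in one [4+2] step.
- For it: the ring and all four stereocentres arise at once. The E,E diene places the C3 and C6 oxygens cis, the dienophile supplies the cis C1/C2 diol as a carbonate, and an endo chelated acyl group puts C7 on the face of the two acetoxy groups. That is the relative configuration of 20. On stereocentre economy and convergence this route is stronger than the chosen one.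
- Against it: A2 has an oxygen donor on each alkene carbon and A1 is substituted at both reacting termini, so a deactivated dienophile meets a hindered, only moderately electron-rich diene. The forcing this usually needs fits poorly with a chiral Lewis acid, and the carbonate oxygens can compete with the imide for copper.
- The larger problem follows A3. Its C3 and C6 oxygens are both acetates in near-identical allylic surroundings, yet 20 needs a benzoate on one and an acetate on the other. C7 is at the carboxylic acid level and must be reduced beside two acetates and a carbonate. The carbonate must then be opened so that C1 stays free while C2 is acetylated. Such 3,6-diacyloxycyclohexenes with an acyl group at C1 are also prone to β-elimination toward arenes.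
- Comparison: the chosen route gives up the one-step stereochemical payoff but brings in each oxygen separately (C7 as benzoate from the start, C6 from the epoxide, C3 directly as benzoate), so no two like esters need to be distinguished.

**Alternative 2:** C1–C6 is disconnected by a retro-Ireland–Claisen step. The carbocycle unfolds to δ-lactone A5, a 2,3,4-tri-O-benzyl hexono-1,5-lactone of gluco configuration whose C5 carries a 2-benzyloxyvinyl group, to be made from D-glucose A4. The lactone carbonyl becomes C7, sugar carbons C2–C5 become ring carbons C1–C4, and the vinyl ether supplies C5 and C6. Forward, KN(SiMe3)2/Me3SiCl would give the silyl ketene acetal, which on warming rearranges [3,3] with cleavage of the ring C4–O bond to acid A6.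
- For it: C2 and C3 come from the chiral pool with certainty, the quaternary centre forms in the C–C bond-forming event, and chirality transfer in a ring-constrained sigmatropic shift is dependable. In certainty of absolute configuration it is stronger than a catalyst-controlled desymmetrisation.
- Against it: A5 needs a long sequence from A4 (protection, oxidation at C6, enol ether olefination with defined geometry, lactone formation). Its enolate has a β-benzyloxy group placed for E1cB loss in competition with O-silylation. The C1 and C6 configurations depend jointly on enol ether geometry and on a boat- or chair-like transition state.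
- A6 carries four identical benzyl ethers and a carboxylic acid. These must become one free hydroxyl, two acetates, two benzoates and a CH2O unit, and hydrogenolysis is barred by the ring alkene.
- Comparison: step count and protecting-group traffic are much heavier than in the chosen route, which runs twelve steps from a cheap symmetric dienone and installs the esters in final form.

**Alternative 3:** The C3–C4 bond is cut, giving the open-chain (Z)-iodoalkenyl aldehyde A8, to be assembled from L-erythrulose A7. CrCl2 with catalytic NiCl2 would convert the iodoalkene into an alkenylchromium species that adds to the C3 aldehyde and closes the ring to cyclohexenol A9.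
- For it: A9 already holds both acetates, the C7 benzoate and the protected C1 oxygen, so only C3 benzoylation and desilylation remain. That endgame is shorter and cleaner than the six steps after the key step here, and the chromium chemistry tolerates esters.
- Against it: the C3 carbinol centre forms in the cyclisation with only the adjacent C2 acetate to guide it, and no strong element secures the required trans C2/C3 relation. A8 has three contiguous stereocentres including quaternary C1, of which A7 supplies one, so two must be built by acyclic stereocontrol at a ketone. A8 is also an α-acyloxy aldehyde in an open-chain polyol ester array, exposed to epimerisation at C2, β-elimination and acyl migration before ring closure.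
- Comparison: the risk is spread over a long acyclic prelude and a cyclisation of uncertain diastereoselectivity. The chosen route keeps the ring from the first step, creates every stereocentre on a rigid six-membered template, and concentrates the uncertainty in one catalytic step for which a resolution is available.

Key step: step 6

Assumption: the route is written for the cinchona-derived ammonium salt that selects the enone arm leading to 12; the sense of induction cannot be predicted with confidence for this substrate, and the choice lies between the pseudoenantiomeric N-benzylcinchoninium and N-benzylcinchonidinium chlorides.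

## Route

Step 1
Reactants: 2 (chloromethyl)(isopropoxy)dimethylsilane; 1 4,4-dimethoxycyclohexa-2,5-dien-1-one
Product: 4 1-{[isopropoxy(dimethyl)silyl]methyl}-4,4-dimethoxycyclohexa-2,5-dien-1-ol, via Grignard reagent 3 (not isolated)
Conditions: Mg, cat. BrCH2CH2Br, THF, reflux; then 1, THF, 0 °C; aq NH4Cl; product used crude
Reagents that add atoms: (chloromethyl)(isopropoxy)dimethylsilane (2), CC(C)O[Si](C)(C)CCl
Why: Magnesium inserts into the C–Cl bond of 2 to give the α-silyl Grignard reagent 3, a hydroxymethyl anion equivalent, which adds 1,2 to the carbonyl of monoketal 1 (Grignard addition); the new carbinol carbon is not stereogenic because both ring arms are identical, and the β-hydroxysilane is carried on crude to forestall Peterson elimination.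

Step 2
Reactants: 4 1-{[isopropoxy(dimethyl)silyl]methyl}-4,4-dimethoxycyclohexa-2,5-dien-1-ol
Product: 5 1-(hydroxymethyl)-4,4-dimethoxycyclohexa-2,5-dien-1-ol
Conditions: 30% H2O2, KF, KHCO3, THF/MeOH 1:1, rt
Reagents that add atoms: hydrogen peroxide, OO
Why: Tamao–Fleming oxidation: fluoride activates the alkoxysilane, hydroperoxide adds to silicon and the CH2 group migrates from silicon to oxygen; the bicarbonate-buffered medium leaves the acid-labile ketal and the bis-allylic tertiary alcohol untouched.

Step 3
Reactants: 5 1-(hydroxymethyl)-4,4-dimethoxycyclohexa-2,5-dien-1-ol; 6 benzoyl chloride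
Product: 7 (1-hydroxy-4,4-dimethoxycyclohexa-2,5-dien-1-yl)methyl benzoate
Conditions: BzCl (1.05 equiv), Et3N, cat. DMAP, CH2Cl2, 0 °C
Reagents that add atoms: benzoyl chloride (6), O=C(Cl)c1ccccc1
Why: DMAP-catalysed acylation of the primary hydroxyl is far faster than that of the tertiary bis-allylic one, and the basic medium protects the ketal; placing the benzoate now ensures that no free C7 alkoxide is present once the dienone is unmasked, where it would fragment with loss of formaldehyde.

Step 4
Reactants: 7 (1-hydroxy-4,4-dimethoxycyclohexa-2,5-dien-1-yl)methyl benzoate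
Product: 8 (1-hydroxy-4-oxocyclohexa-2,5-dien-1-yl)methyl benzoate
Conditions: AcOH/H2O/THF (1:1:4), rt
Reagents that add atoms: water, O
Why: Acid-catalysed ketal hydrolysis through the dienyl oxocarbenium ion; quinol ketals hydrolyse under acid this mild, which avoids ionising the tertiary carbinol or starting a dienone–phenol rearrangement.

Step 5
Reactants: 8 (1-hydroxy-4-oxocyclohexa-2,5-dien-1-yl)methyl benzoate; 9 chlorotriethylsilane
Product: 10 [4-oxo-1-(triethylsilyloxy)cyclohexa-2,5-dien-1-yl]methyl benzoate
Conditions: Et3SiCl, imidazole, cat. DMAP, DMF, 0 °C to rt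
Reagents that add atoms: chlorotriethylsilane (9), CC[Si](Cl)(CC)CC
Why: Silylation of a tertiary hydroxyl that is flanked by two sp2 carbons and therefore accessible; the silyl ether removes the hydrogen-bond donor that would steer a peroxide syn and supplies the bulk that should shield its own face in step 6.

Step 6
Reactants: 10 [4-oxo-1-(triethylsilyloxy)cyclohexa-2,5-dien-1-yl]methyl benzoate
Product: 12 [(1R,5R,6S)-2-oxo-5-(triethylsilyloxy)-7-oxabicyclo[4.1.0]hept-3-en-5-yl]methyl benzoate, via peroxy enolate 11 (not isolated)
Conditions: tBuOOH (1.1 equiv, in decane), N-benzylcinchoninium or N-benzylcinchonidinium chloride (10 mol %, whichever pseudoenantiomer leads to 12), 0.1 M aq NaOH (20 mol %), toluene, 0 °C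
Reagents that add atoms: tert-butyl hydroperoxide, CC(C)(C)OO
Why: This is a Weitz–Scheffer epoxidation under phase transfer: hydroxide deprotonates tBuOOH at the interface and the chiral ammonium cation carries tert-butylperoxide into toluene as a contact ion pair, which adds in conjugate fashion to C6 of one enone arm of 10 to give peroxy enolate 11. The enolate carbon C5 then attacks the proximal peroxide oxygen and expels tert-butoxide, closing the oxirane in a 3-exo-tet mode; the closure is irreversible and necessarily cis-fused, so C5 follows from C6. The closest known reaction type is the cinchona-ammonium phase-transfer epoxidation of quinone monoketals and other cyclohexadienones with alkyl hydroperoxides. C6 is set in the addition step: which arm reacts should be decided by the catalyst, whose C9 hydroxyl can hydrogen-bond the dienone carbonyl while the N-benzylquinuclidinium unit holds the peroxide over one arm, and which face reacts should be decided by the substrate. The peroxide should approach C6 anti to the C1–O bond, because Et3SiO is the bulkier C1 substituent, an electronegative substituent prefers to lie antiperiplanar to the forming bond, and no free hydroxyl is present to guide the reagent syn. C1 becomes stereogenic only because the two arms are now different, so its configuration is the joint result of arm and face selection. The step therefore needs enantiotopic-arm selectivity from the catalyst, anti facial selectivity from the silyl ether and arrest at the mono-epoxide by limiting the hydroperoxide; a second epoxidation, where it occurs, should preferentially consume the minor enantiomer, whose catalyst-preferred arm is still intact. Dilute hydroxide in a two-phase system should keep the hindered benzoate from saponification.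

Step 7
Reactants: 12 [(1R,5R,6S)-2-oxo-5-(triethylsilyloxy)-7-oxabicyclo[4.1.0]hept-3-en-5-yl]methyl benzoate
Product: 15 [(1R,6S)-6-hydroxy-1-(triethylsilyloxy)cyclohexa-2,4-dien-1-yl]methyl benzoate, via epoxy hydrazone 13 (not isolated), via alkenyl diazene 14 (not isolated)
Conditions: N2H4·H2O (2.5 equiv), AcOH (0.5 equiv), MeOH, 0 °C to rt; neutral work-up
Reagents that add atoms: none
Why: Wharton transposition: hydrazone 13 forms at C4, its tautomerisation opens the oxirane at C5–O to give alkenyl diazene 14, and loss of N2 places hydrogen on C4 and leaves C4=C5 in conjugation with C2=C3; the C6–O bond is never broken, so C6 keeps its configuration and C1 is untouched.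

Step 8
Reactants: 15 [(1R,6S)-6-hydroxy-1-(triethylsilyloxy)cyclohexa-2,4-dien-1-yl]methyl benzoate
Product: 16 [(1R,6S)-6-acetoxy-1-(triethylsilyloxy)cyclohexa-2,4-dien-1-yl]methyl benzoate
Conditions: Ac2O, pyridine, cat. DMAP, CH2Cl2, 0 °C
Reagents that add atoms: acetic anhydride, CC(=O)OC(C)=O
Why: DMAP-catalysed esterification of the only free (secondary) hydroxyl; the base-buffered medium spares the acid-sensitive dienyl system and fixes the C6 acetate before the tertiary hydroxyl is unmasked.

Step 9
Reactants: 16 [(1R,6S)-6-acetoxy-1-(triethylsilyloxy)cyclohexa-2,4-dien-1-yl]methyl benzoate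
Product: 17 [(1R,6S)-6-acetoxy-1-hydroxycyclohexa-2,4-dien-1-yl]methyl benzoate
Conditions: HF·pyridine, excess pyridine, THF, 0 °C to rt
Reagents that add atoms: none
Why: Fluoride-driven Si–O cleavage under pyridine-buffered conditions; no alkoxide is formed, so the C6 acetate and C7 benzoate should not migrate to C1, and the medium is too weakly acidic to dehydrate the dienol toward an arene.

Step 10
Reactants: 17 [(1R,6S)-6-acetoxy-1-hydroxycyclohexa-2,4-dien-1-yl]methyl benzoate
Product: 18 [(1S,4S,5R,6S)-4-acetoxy-5-hydroxy-7-oxabicyclo[4.1.0]hept-2-en-5-yl]methyl benzoate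
Conditions: VO(acac)2 (5 mol %), tBuOOH (1.3 equiv, in decane), CH2Cl2, 0 °C to rt
Reagents that add atoms: tert-butyl hydroperoxide, CC(C)(C)OO
Why: Vanadium-catalysed hydroxyl-directed epoxidation: the tertiary alcohol binds vanadium together with the alkyl peroxide and oxygen is delivered within the complex to the allylic C2=C3 bond on the hydroxyl face, setting C2 and C3 with both C–O bonds syn to C1–OH; C4=C5 is only homoallylic to the hydroxyl and is deactivated by its allylic acetate.

Step 11
Reactants: 18 [(1S,4S,5R,6S)-4-acetoxy-5-hydroxy-7-oxabicyclo[4.1.0]hept-2-en-5-yl]methyl benzoate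
Product: 19 [(1S,2S,3R,6S)-6-acetoxy-3-(benzoyloxy)-1,2-dihydroxycyclohex-4-en-1-yl]methyl benzoate
Conditions: PhCO2H (2 equiv), Ti(OiPr)4 (1.5 equiv), CH2Cl2, 0 °C to rt; aq tartaric acid work-up
Reagents that add atoms: benzoic acid, O=C(O)c1ccccc1
Why: Ti(OiPr)4-mediated opening of a 2,3-epoxy alcohol by a carboxylic acid: the titanium alkoxide of C1–OH chelates the oxirane oxygen and benzoate attacks C3, which is also the allylic carbon, in SN2 fashion with inversion; C3–OBz thus ends trans to the C2 hydroxyl, which keeps the oxirane oxygen cis to C1–OH.

Step 12
Reactants: 19 [(1S,2S,3R,6S)-6-acetoxy-3-(benzoyloxy)-1,2-dihydroxycyclohex-4-en-1-yl]methyl benzoate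
Product: 20 [(1R,2S,3R,6S)-2,6-diacetoxy-3-(benzoyloxy)-1-hydroxycyclohex-4-en-1-yl]methyl benzoate
Conditions: Ac2O (1.5 equiv), pyridine, cat. DMAP, CH2Cl2, 0 °C
Reagents that add atoms: acetic anhydride, CC(=O)OC(C)=O
Why: Acetylation of the only secondary hydroxyl; the tertiary C1 hydroxyl should not react at this temperature with limited anhydride, and the short, cold reaction gives the C3 benzoate little chance to migrate.

## Compound list

1 | 4,4-dimethoxycyclohexa-2,5-dien-1-one | COC1(OC)C=CC(=O)C=C1 | starting material
2 | (chloromethyl)(isopropoxy)dimethylsilane | CC(C)O[Si](C)(C)CCl | starting material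
3 | chloro{[isopropoxy(dimethyl)silyl]methyl}magnesium (Grignard reagent, formed in the flask) | CC(C)O[Si](C)(C)C[Mg]Cl | intermediate
4 | 1-{[isopropoxy(dimethyl)silyl]methyl}-4,4-dimethoxycyclohexa-2,5-dien-1-ol | COC1(OC)C=CC(O)(C[Si](C)(C)OC(C)C)C=C1 | intermediate
5 | 1-(hydroxymethyl)-4,4-dimethoxycyclohexa-2,5-dien-1-ol | COC1(OC)C=CC(O)(CO)C=C1 | intermediate
6 | benzoyl chloride | O=C(Cl)c1ccccc1 | starting material
7 | (1-hydroxy-4,4-dimethoxycyclohexa-2,5-dien-1-yl)methyl benzoate | COC1(OC)C=CC(O)(COC(=O)c2ccccc2)C=C1 | intermediate
8 | (1-hydroxy-4-oxocyclohexa-2,5-dien-1-yl)methyl benzoate | O=C1C=CC(O)(COC(=O)c2ccccc2)C=C1 | intermediate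
9 | chlorotriethylsilane | CC[Si](Cl)(CC)CC | starting material
10 | [4-oxo-1-(triethylsilyloxy)cyclohexa-2,5-dien-1-yl]methyl benzoate (achiral; mirror plane through C7, C1, C4) | O=C1C=CC(O[Si](CC)(CC)CC)(COC(=O)c2ccccc2)C=C1 | intermediate
11 | [(1R,6S)-6-(tert-butylperoxy)-4-oxido-1-(triethylsilyloxy)cyclohexa-2,4-dien-1-yl]methyl benzoate (peroxy enolate, ammonium ion pair, formed in the flask; peroxy group anti to Et3SiO) | CC(C)(C)OO[C@H]1C=C([O-])C=C[C@@]1(O[Si](CC)(CC)CC)COC(=O)c1ccccc1 | intermediate
12 | [(1R,5R,6S)-2-oxo-5-(triethylsilyloxy)-7-oxabicyclo[4.1.0]hept-3-en-5-yl]methyl benzoate (C5,C6-oxirane anti to Et3SiO, on the CH2OBz face) | O=C1C=C[C@@](O[Si](CC)(CC)CC)(COC(=O)c2ccccc2)[C@H]2O[C@@H]12 | intermediate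
13 | [(1S,5R,6S)-2-hydrazinylidene-5-(triethylsilyloxy)-7-oxabicyclo[4.1.0]hept-3-en-5-yl]methyl benzoate (hydrazone of 12, formed in the flask) | NN=C1C=C[C@@](O[Si](CC)(CC)CC)(COC(=O)c2ccccc2)[C@H]2O[C@@H]12 | intermediate
14 | [(1R,6S)-4-diazenyl-6-hydroxy-1-(triethylsilyloxy)cyclohexa-2,4-dien-1-yl]methyl benzoate (alkenyl diazene, formed in the flask) | O[C@H]1C=C(N=N)C=C[C@@]1(O[Si](CC)(CC)CC)COC(=O)c1ccccc1 | intermediate
15 | [(1R,6S)-6-hydroxy-1-(triethylsilyloxy)cyclohexa-2,4-dien-1-yl]methyl benzoate (C6–OH trans to C1–OSiEt3) | O[C@H]1C=CC=C[C@@]1(O[Si](CC)(CC)CC)COC(=O)c1ccccc1 | intermediate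
16 | [(1R,6S)-6-acetoxy-1-(triethylsilyloxy)cyclohexa-2,4-dien-1-yl]methyl benzoate | CC(=O)O[C@H]1C=CC=C[C@@]1(O[Si](CC)(CC)CC)COC(=O)c1ccccc1 | intermediate
17 | [(1R,6S)-6-acetoxy-1-hydroxycyclohexa-2,4-dien-1-yl]methyl benzoate | CC(=O)O[C@H]1C=CC=C[C@@]1(O)COC(=O)c1ccccc1 | intermediate
18 | [(1S,4S,5R,6S)-4-acetoxy-5-hydroxy-7-oxabicyclo[4.1.0]hept-2-en-5-yl]methyl benzoate (C2,C3-oxirane syn to C1–OH) | CC(=O)O[C@H]1C=C[C@@H]2O[C@@H]2[C@@]1(O)COC(=O)c1ccccc1 | intermediate
19 | [(1S,2S,3R,6S)-6-acetoxy-3-(benzoyloxy)-1,2-dihydroxycyclohex-4-en-1-yl]methyl benzoate (route locants; C2–OH cis to C1–OH, C3–OBz trans to C2–OH) | CC(=O)O[C@H]1C=C[C@@H](OC(=O)c2ccccc2)[C@H](O)[C@@]1(O)COC(=O)c1ccccc1 | intermediate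
20 | [(1R,2S,3R,6S)-2,6-diacetoxy-3-(benzoyloxy)-1-hydroxycyclohex-4-en-1-yl]methyl benzoate (route locants) | CC(=O)O[C@H]1C=C[C@@H](OC(=O)c2ccccc2)[C@H](OC(C)=O)[C@@]1(O)COC(=O)c1ccccc1 | target

## Step count and risk

Total step count: 12. Longest linear sequence: 12 steps (1 and 2 to 20).

**Step 6 (key step).** The most likely failure is insufficient discrimination between the two enantiotopic enone arms. They differ only through the remote C1 substituents, so the mono-epoxide may form with low enantiomeric purity. Secondary risks are leakage to the face syn to the silyloxy group, and hydroxide attack on the benzoate followed by fragmentation of the resulting alkoxide. Fallback, from 10 back to the route at 15: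
- An achiral Weitz–Scheffer epoxidation (tBuOOH, DBU, CH2Cl2, 0 °C) would give 12 together with its mirror image, [(1S,5S,6R)-2-oxo-5-(triethylsilyloxy)-7-oxabicyclo[4.1.0]hept-3-en-5-yl]methyl benzoate F1.
- The conditions of step 7 applied to this mixture would give 15 and its mirror image, [(1S,6R)-6-hydroxy-1-(triethylsilyloxy)cyclohexa-2,4-dien-1-yl]methyl benzoate F2.
- A lipase (Candida antarctica lipase B or Pseudomonas cepacia lipase, vinyl acetate, tert-butyl methyl ether) would then resolve the pair. The empirical size rule for lipase acylation of secondary alcohols predicts that the (6R) alcohol reacts faster, giving [(1S,6R)-6-acetoxy-1-(triethylsilyloxy)cyclohexa-2,4-dien-1-yl]methyl benzoate F3.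
- Alcohol 15 stays unacylated, is separated by chromatography and re-enters at step 8.

**Step 7.** Hydrazine may cleave the benzoate, add to the remaining enone, or promote silyl or acyl shift to the new C6 oxygen. The arene-hydrate-like dienol may also lose its C1 oxygen and aromatise in the acidic medium. Fallback, from 12 back to the route at 15, with no hydrazine and no acid:
- Luche reduction (NaBH4, CeCl3·7H2O, MeOH, −78 °C) gives the C4 carbinol, [(5R,6S)-2-hydroxy-5-(triethylsilyloxy)-7-oxabicyclo[4.1.0]hept-3-en-5-yl]methyl benzoate F4; either C4 epimer serves.
- 1,1′-Thiocarbonyldiimidazole (cat. DMAP, CH2Cl2) converts it into the O-thiocarbonylimidazolide F5.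
- Bu3SnH/AIBN (toluene, 80 °C) then generates the C4 radical in a Barton–McCombie-type process. The radical opens the oxirane at C5–O and the C6 alkoxyl radical takes hydrogen from the stannane, giving 15.

**Step 10.** Oxygen transfer may compete at C4=C5, the tertiary dienol or the vinyl epoxide may ionise under the Lewis-acidic vanadium and aromatise, or the allylic alcohol may undergo 1,3-transposition. Fallback, from 17 back to the route at 19, bypassing 18:
- Hydrogen-bond-directed dihydroxylation (OsO4/TMEDA, stoichiometric, CH2Cl2, −78 °C; aq Na2SO3) adds two hydroxyls to C2=C3 on the face of C1–OH. This gives the all-cis triol, [(1S,2S,3S,6S)-6-acetoxy-1,2,3-trihydroxycyclohex-4-en-1-yl]methyl benzoate F6.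
- A Mitsunobu reaction (PPh3, DIAD, PhCO2H, THF, 0 °C) at the allylic and less hindered C3 hydroxyl inverts C3 and installs the benzoate, giving 19.

**Step 11.** The vinyl epoxide may open by SN2′ attack at C5 or ionise to an allyl cation with loss of stereochemical integrity at C3. The titanium alkoxide may also promote acyl migration among the C1, C2, C3 and C7 oxygens. Fallback, from 18 back to the route at 19:
- Hydrolysis in buffered water (THF/H2O, pH 6, 40 °C) opens the oxirane at the allylic carbon to the trans diol, [(1S,2S,3R,6S)-6-acetoxy-1,2,3-trihydroxycyclohex-4-en-1-yl]methyl benzoate F7.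
- The C3 hydroxyl is allylic and remote from the quaternary centre. It is benzoylated selectively (BzCl, 1.0 equiv, 2,4,6-collidine, CH2Cl2, −40 °C) to give 19.

## Further compounds

F1 | step 6 | [(1S,5S,6R)-2-oxo-5-(triethylsilyloxy)-7-oxabicyclo[4.1.0]hept-3-en-5-yl]methyl benzoate (mirror image of 12) | O=C1C=C[C@](O[Si](CC)(CC)CC)(COC(=O)c2ccccc2)[C@@H]2O[C@H]12
F2 | step 6 | [(1S,6R)-6-hydroxy-1-(triethylsilyloxy)cyclohexa-2,4-dien-1-yl]methyl benzoate (mirror image of 15) | O[C@@H]1C=CC=C[C@]1(O[Si](CC)(CC)CC)COC(=O)c1ccccc1
F3 | step 6 | [(1S,6R)-6-acetoxy-1-(triethylsilyloxy)cyclohexa-2,4-dien-1-yl]methyl benzoate (mirror image of 16) | CC(=O)O[C@@H]1C=CC=C[C@]1(O[Si](CC)(CC)CC)COC(=O)c1ccccc1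
F4 | step 7 | [(5R,6S)-2-hydroxy-5-(triethylsilyloxy)-7-oxabicyclo[4.1.0]hept-3-en-5-yl]methyl benzoate (C4 carbinol of 12 in route locants, carbinol centre unassigned) | OC1C=C[C@@](O[Si](CC)(CC)CC)(COC(=O)c2ccccc2)[C@H]2O[C@@H]12
F5 | step 7 | O-thiocarbonylimidazolide of F4: O-[5-(benzoyloxymethyl)-5-(triethylsilyloxy)-7-oxabicyclo[4.1.0]hept-3-en-2-yl] 1H-imidazole-1-carbothioate (carbinol centre unassigned) | S=C(OC1C=C[C@@](O[Si](CC)(CC)CC)(COC(=O)c2ccccc2)[C@H]2O[C@@H]12)n1ccnc1
F6 | step 10 | [(1S,2S,3S,6S)-6-acetoxy-1,2,3-trihydroxycyclohex-4-en-1-yl]methyl benzoate (route locants; C1, C2 and C3 hydroxyls all cis) | CC(=O)O[C@H]1C=C[C@H](O)[C@H](O)[C@@]1(O)COC(=O)c1ccccc1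
F7 | step 11 | [(1S,2S,3R,6S)-6-acetoxy-1,2,3-trihydroxycyclohex-4-en-1-yl]methyl benzoate (route locants; C3–OH trans to C2–OH) | CC(=O)O[C@H]1C=C[C@@H](O)[C@H](O)[C@@]1(O)COC(=O)c1ccccc1
A1 | alternative 1 | (1E,3E)-buta-1,3-diene-1,4-diyl diacetate | CC(=O)O/C=C/C=C/OC(C)=O
A2 | alternative 1 | 3-(2-oxo-1,3-dioxole-4-carbonyl)-1,3-oxazolidin-2-one | O=C1OC=C(O1)C(=O)N1CCOC1=O
A3 | alternative 1 | 3,6-diacetoxy-1,2-carbonyldioxycyclohex-4-ene-1-carbonyl oxazolidinone (cycloadduct, configuration of 20) | CC(=O)O[C@H]1C=C[C@@H](OC(C)=O)[C@@H]2OC(=O)O[C@]12C(=O)N1CCOC1=O
A4 | alternative 2 | D-glucose (open-chain form) | OC[C@H]([C@H]([C@@H]([C@H](C=O)O)O)O)O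
A5 | alternative 2 | 3,4,5-tris(benzyloxy)-6-[2-(benzyloxy)ethenyl]oxan-2-one (D-gluco configuration, enol ether geometry left open) | O=C1O[C@H](C=COCc2ccccc2)[C@@H](OCc2ccccc2)[C@H](OCc2ccccc2)[C@H]1OCc1ccccc1
A6 | alternative 2 | 1,2,3,6-tetrakis(benzyloxy)cyclohex-4-ene-1-carboxylic acid (configuration of 20) | C(c1ccccc1)O[C@H]1C=C[C@@H](OCc2ccccc2)[C@H](OCc2ccccc2)[C@@]1(OCc1ccccc1)C(=O)O
A7 | alternative 3 | L-erythrulose, (3S)-1,3,4-trihydroxybutan-2-one | O=C(CO)[C@@H](O)CO
A8 | alternative 3 | open-chain (Z)-iodoalkenyl aldehyde: 2,4-diacetoxy-3-(benzoyloxymethyl)-6-iodo-3-(triethylsilyloxy)hex-5-enal (configuration of 20 at the three stereocentres) | O=C[C@H](OC(C)=O)[C@@](O[Si](CC)(CC)CC)(COC(=O)c1ccccc1)[C@@H](OC(C)=O)/C=C\I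
A9 | alternative 3 | C3 cyclohexenol: [2,6-diacetoxy-3-hydroxy-1-(triethylsilyloxy)cyclohex-4-en-1-yl]methyl benzoate (configuration of 20) | CC(=O)O[C@H]1C=C[C@@H](O)[C@H](OC(C)=O)[C@@]1(O[Si](CC)(CC)CC)COC(=O)c1ccccc1
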